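Which of ochre and amber ends with the larger share of first product among its adducts, and how large is that share in each?

| flask | substrate | partner | remark | time |
|---|---|---|---|---|
| winter | 1.7 M | 0.59 M | run made earlier |  |
| noon | 1.7 M | 1.3 M | run made earlier |  |
| autumn | 1.9 M | 1.7 M | run made earlier |  |
| ochre | 1.7 M | 1.70 M |  | 12 h |
| amber | 2.5 M | 0.800 M |  | 50 h |

- winter (time / h: first product / %, bis adduct / %): 0.417: 8, 1; 1.33: 18, 3; 2.50: 21, 7; 4.00: 20, 5; 5.00: 20, 5; 6.00: 18, 3; 8.00: 19, 3
- noon (time / h: first product / %, bis adduct / %): 1.33: 27, 12; 2.50: 25, 17; 4.00: 26, 19; 5.00: 26, 20; 6.00: 28, 21; 8.00: 27, 20
- autumn (time / h: first product / %, bis adduct / %): 1.50: 30, 17; 3.00: 30, 19; 5.00: 29, 24; 6.00: 29, 27; 8.00: 28, 19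

(standard deviation of a reading: 2 percentage points)

1. which of the two ends with the higher share of first product in all that became first product or bis adduct or triple product ("neither" if they lie within 2 percentage points) (ochre / amber / neither)
2. share of first product in all that became first product or bis adduct or triple product, ochre
3. share of first product in all that became first product or bis adduct or triple product, amber



At the bench I count equivalents: I take partner as the limiting reagent and let each partner make one bond, so [partner]/[substrate] at the charge should give the bonds per substrate. I then expect bis adduct over first product to equal that number, which makes the share of first product one over one plus the bonds per substrate. I test this on the last 4 readings of a run, counting first product plus twice bis adduct. Winter finds 0.273 bonds per substrate with a ratio of 0.208, and autumn finds 0.735 with 0.767, so the ratio follows the bonds found, roughly.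

But the bonds found fall short of the equivalents charged, and I compute just that correction. The part of the charged partner found in first product and bis adduct reads 78.5% in winter, 87.3% in noon and 82.1% in autumn. Their mean, 82.7%, is my landing yield, the fraction of charged partner that ends as bonds. The rule's border is the ratio of charges, tried from 0.347 to 0.895: amber at 0.320 lies below that range and ochre at 1.00 above it, so both figures are extrapolations, and I hold them only to a few points. Ochre then counts 0.827 bonds, a share of 54.7%, and amber counts 0.264, a share of 79.1%, so I expect amber to be higher.

The forecast says amber, with 46% for ochre and 78% for amber, on the ground that “Final selectivity then depends on the partner/substrate ratio”; my ochre figure lies above its figure.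

The simulation gives amber, with 51.1% for ochre and 80.7% for amber.

    substrate + partner → first product (k = 0.585 M⁻¹ h⁻¹)
    partner + first product → bis adduct (k = 0.904 M⁻¹ h⁻¹)
    partner + bis adduct ⇌ triple product (K = 0.809 M⁻¹, k = 0.850 M⁻¹ h⁻¹)
    partner → decomposed reagent (k = 0.181 h⁻¹)

In ochre at 12.0 h, partner is down to 0.016% of its charge, first product and bis adduct hold 84.6% of that charge against my landing yield of 82.7%, and 0.260 M of decomposed reagent stands beside them. A neighbour of ochre with partner cut to 0.68 M counts 0.331 bonds per substrate, hence a share of 75.2%; that flask ends with 21.6% first product, 6.26% bis adduct and a share of 77.5%.

(The runs were generated by integration for substances that don't exist, noise included.)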